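**Retrosynthetic overview**
1. Target 12 comes from the bis-MOM flavanone 11 by global MOM removal.
2. Ring C of 11 is closed last by making the C3–C4 bond: an enantioselective rhodium-catalysed intramolecular hydroacylation of the achiral aldehyde 10 adds the formyl C–H across a 1,1-disubstituted aryl enol ether, closing the pyranone and setting C2 in one isomerization.
3. Enabling feature: C2 of ring C carries both the ring oxygen O1 and the 4-oxyphenyl group, and C3 is a bare methylene next to the C4 carbonyl on ring A. The open form O1–C2(aryl)=C3H2 ortho to a C4 formyl group on ring A is therefore an isomer of ring C.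
4. Enol ether 10 comes from Petasis methylenation of aryl ester 8 (formyl group masked as its dimethyl acetal), made from phenol 5 and acid 6.
5. Ring A is bought as an arene and dressed first: 5 from twofold Suzuki prenylation of dibromide 3, from 2,4-dihydroxybenzaldehyde 1. Ring B is bought with 6. Ring order: A and B purchased, C formed in step 8.

Key step: step 8

Assumption: 4-(methoxymethoxy)benzoic acid and prenylboronic acid pinacol ester are taken as purchasable building blocks, and the enantiomer of the chiral ligand that delivers 11 in step 8 is fixed in a model run.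

**Step 1**
Reactants: 1 2,4-dihydroxybenzaldehyde
Product: 2 2-hydroxy-4-(methoxymethoxy)benzaldehyde
Conditions: MOMCl (1.1 equiv), K2CO3, acetone, 0 °C to rt
Reagents that add atoms: chloromethyl methyl ether, COCCl
Why: Williamson-type O-alkylation (MOM acetal formation) occurs at the more acidic, unencumbered 4-OH because the 2-OH is tied up in an intramolecular hydrogen bond to the formyl group.

**Step 2**
Reactants: 2 2-hydroxy-4-(methoxymethoxy)benzaldehyde
Product: 3 3,5-dibromo-2-hydroxy-4-(methoxymethoxy)benzaldehyde
Conditions: NBS (2.1 equiv), MeCN, 0 °C to rt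
Reagents that add atoms: N-bromosuccinimide, O=C1CCC(=O)N1Br
Why: Electrophilic aromatic bromination is directed by the free phenol to C3 and C5 (both also ortho to the MOM ether), while C6 is meta to both oxygens and stays untouched, and the neutral succinimide by-product spares the MOM ether.

**Step 3**
Reactants: 3 3,5-dibromo-2-hydroxy-4-(methoxymethoxy)benzaldehyde; 4 4,4,5,5-tetramethyl-2-(3-methylbut-2-en-1-yl)-1,3,2-dioxaborolane (prenylboronic acid pinacol ester, 3 equiv)
Product: 5 2-hydroxy-4-(methoxymethoxy)-3,5-bis(3-methylbut-2-en-1-yl)benzaldehyde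
Conditions: Pd(dppf)Cl2 (10 mol%), K3PO4, THF/H2O, 70 °C
Reagents that add atoms: none
Why: Twofold Suzuki–Miyaura allyl–aryl coupling in which the σ-allyl palladium intermediates reductively eliminate through the less hindered primary terminus to give linear prenyl groups, the substrate reacting as its phenoxide, which lowers the electrophilicity of the formyl group towards allylboration.

**Step 4**
Reactants: 5 2-hydroxy-4-(methoxymethoxy)-3,5-bis(3-methylbut-2-en-1-yl)benzaldehyde; 6 4-(methoxymethoxy)benzoic acid
Product: 7 6-formyl-3-(methoxymethoxy)-2,4-bis(3-methylbut-2-en-1-yl)phenyl 4-(methoxymethoxy)benzoate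
Conditions: DCC, DMAP (cat.), CH2Cl2, rt
Reagents that add atoms: none
Why: Steglich esterification (carbodiimide activation with acyl transfer by DMAP) acylates even the hindered, hydrogen-bonded phenol under neutral conditions that leave MOM ethers, prenyl groups and the formyl group alone.

**Step 5**
Reactants: 7 6-formyl-3-(methoxymethoxy)-2,4-bis(3-methylbut-2-en-1-yl)phenyl 4-(methoxymethoxy)benzoate
Product: 8 6-(dimethoxymethyl)-3-(methoxymethoxy)-2,4-bis(3-methylbut-2-en-1-yl)phenyl 4-(methoxymethoxy)benzoate
Conditions: HC(OMe)3, PPTS (cat.), CH2Cl2, rt; Et3N quench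
Reagents that add atoms: trimethyl orthoformate, COC(OC)OC
Why: Acid-catalysed acetalization driven by the orthoester masks the formyl group, which would otherwise be methylenated ahead of the ester in step 6, and PPTS is too weak to touch the MOM ethers or the prenyl groups.

**Step 6**
Reactants: 8 6-(dimethoxymethyl)-3-(methoxymethoxy)-2,4-bis(3-methylbut-2-en-1-yl)phenyl 4-(methoxymethoxy)benzoate
Product: 9 1-(dimethoxymethyl)-4-(methoxymethoxy)-2-({1-[4-(methoxymethoxy)phenyl]ethenyl}oxy)-3,5-bis(3-methylbut-2-en-1-yl)benzene
Conditions: Cp2TiMe2 (3 equiv), toluene, 70 °C, dark; filtration through basic Al2O3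
Reagents that add atoms: dimethyltitanocene, C[Ti](C)(C1C=CC=C1)C1C=CC=C1
Why: Petasis methylenation, in which Cp2Ti=CH2 formed by thermal loss of methane adds to the ester carbonyl by [2+2] cycloaddition and cycloreverts to the enol ether, is the standard conversion of aryl benzoates into aryl 1-arylvinyl ethers and is non-acidic, so the acetal, the MOM ethers and the trisubstituted prenyl alkenes should survive.

**Step 7**
Reactants: 9 1-(dimethoxymethyl)-4-(methoxymethoxy)-2-({1-[4-(methoxymethoxy)phenyl]ethenyl}oxy)-3,5-bis(3-methylbut-2-en-1-yl)benzene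
Product: 10 4-(methoxymethoxy)-2-({1-[4-(methoxymethoxy)phenyl]ethenyl}oxy)-3,5-bis(3-methylbut-2-en-1-yl)benzaldehyde
Conditions: PPTS (5 mol%), acetone/H2O (20:1), 0 °C; Et3N quench
Reagents that add atoms: water, O
Why: Specific-acid-catalysed acetal hydrolysis through an oxocarbenium ion stabilised by the para and ortho oxygen donors of ring A should be far faster than rate-limiting carbon protonation of the aryl enol ether, whose aryloxy oxygen is a poor donor, so buffered mild acid at low temperature should unmask the aldehyde selectively.

**Step 8**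
Reactants: 10 4-(methoxymethoxy)-2-({1-[4-(methoxymethoxy)phenyl]ethenyl}oxy)-3,5-bis(3-methylbut-2-en-1-yl)benzaldehyde
Product: 11 (2S)-7-(methoxymethoxy)-2-[4-(methoxymethoxy)phenyl]-6,8-bis(3-methylbut-2-en-1-yl)-2,3-dihydro-4H-1-benzopyran-4-one
Conditions: [Rh(cod)Cl]2 (2.5 mol%), DTBM-SEGPHOS (5.5 mol%, the enantiomer that gives the 2S flavanone), NaB[C6H3(CF3)2-3,5]4 (5 mol%), degassed 1,4-dioxane, 60 °C
Reagents that add atoms: none
Why: Proposed new method: oxidative addition of the formyl C–H bond to the cationic bisphosphine complex of monovalent rhodium gives an acyl hydride of trivalent rhodium, the hydride is transferred to C2 of the coordinated 1,1-disubstituted alkene, and C–C reductive elimination from the resulting seven-membered acyl alkyl rhodacycle forms the C3–C4 bond. The closest known reaction type is the enantioselective rhodium bisphosphine catalysed intramolecular hydroacylation of 1,1-disubstituted alkenes, as with 2-(1-substituted vinyl)benzaldehydes giving 3-substituted indanones, ortho-(2-substituted allyl)benzaldehydes giving 3-substituted tetralones and N-(1-arylvinyl)indole-2-carbaldehydes, whereas an aryl 1-arylvinyl ether as the alkene and a flavanone as the product have not been shown. Ring C is closed in the 6-endo-trig mode, both alkene carbons ending up in the pyranone. The C2 stereocentre is set in the hydride transfer under control of the chiral bisphosphine alone (the substrate is achiral): delivery to the Re face of C2 (O > aryl > CH2) gives 2S, and the ligand antipode is to be fixed on a prenyl-free model. The step needs endo over exo regioselectivity, secured by the 1,1-disubstitution because the exo path would have to pass through a tertiary alkyl rhodium and form a quaternary centre in a benzofuranone, and it needs chemoselectivity against the two prenyl alkenes, secured by their trisubstitution and their position meta to the formyl group. Decarbonylation and β-aryloxy elimination are the side paths to watch; the chelating bisphosphine and the ring constraint of the rhodacycle argue against them, and acid-free, dry conditions keep the enol ether intact.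

**Step 9**
Reactants: 11 (2S)-7-(methoxymethoxy)-2-[4-(methoxymethoxy)phenyl]-6,8-bis(3-methylbut-2-en-1-yl)-2,3-dihydro-4H-1-benzopyran-4-one
Product: 12 (2S)-7-hydroxy-2-(4-hydroxyphenyl)-6,8-bis(3-methylbut-2-en-1-yl)-2,3-dihydro-4H-1-benzopyran-4-one
Conditions: HCl (1.25 M in MeOH), 40 °C, short reaction time; NaHCO3 wash at pH 7
Reagents that add atoms: none
Why: Acid-catalysed transacetalization to methanol cleaves both aryl MOM ethers, while the C2 stereocentre, which epimerises only by base-induced ring opening to the chalcone, is not at risk and the short, mild treatment limits acid cyclization of a prenyl group onto the 7-OH.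

**Compound list**
1 | 2,4-dihydroxybenzaldehyde | O=Cc1ccc(O)cc1O | starting material
2 | 2-hydroxy-4-(methoxymethoxy)benzaldehyde | COCOc1ccc(C=O)c(O)c1 | intermediate
3 | 3,5-dibromo-2-hydroxy-4-(methoxymethoxy)benzaldehyde | COCOc1c(Br)cc(C=O)c(O)c1Br | intermediate
4 | 4,4,5,5-tetramethyl-2-(3-methylbut-2-en-1-yl)-1,3,2-dioxaborolane | CC(C)=CCB1OC(C)(C)C(C)(C)O1 | starting material
5 | 2-hydroxy-4-(methoxymethoxy)-3,5-bis(3-methylbut-2-en-1-yl)benzaldehyde | COCOc1c(CC=C(C)C)cc(C=O)c(O)c1CC=C(C)C | intermediate
6 | 4-(methoxymethoxy)benzoic acid | COCOc1ccc(cc1)C(=O)O | starting material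
7 | 6-formyl-3-(methoxymethoxy)-2,4-bis(3-methylbut-2-en-1-yl)phenyl 4-(methoxymethoxy)benzoate | COCOc1ccc(cc1)C(=O)Oc1c(C=O)cc(CC=C(C)C)c(OCOC)c1CC=C(C)C | intermediate
8 | 6-(dimethoxymethyl)-3-(methoxymethoxy)-2,4-bis(3-methylbut-2-en-1-yl)phenyl 4-(methoxymethoxy)benzoate | COCOc1ccc(cc1)C(=O)Oc1c(C(OC)OC)cc(CC=C(C)C)c(OCOC)c1CC=C(C)C | intermediate
9 | 1-(dimethoxymethyl)-4-(methoxymethoxy)-2-({1-[4-(methoxymethoxy)phenyl]ethenyl}oxy)-3,5-bis(3-methylbut-2-en-1-yl)benzene | COCOc1ccc(cc1)C(=C)Oc1c(C(OC)OC)cc(CC=C(C)C)c(OCOC)c1CC=C(C)C | intermediate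
10 | 4-(methoxymethoxy)-2-({1-[4-(methoxymethoxy)phenyl]ethenyl}oxy)-3,5-bis(3-methylbut-2-en-1-yl)benzaldehyde | COCOc1ccc(cc1)C(=C)Oc1c(C=O)cc(CC=C(C)C)c(OCOC)c1CC=C(C)C | intermediate
11 | (2S)-7-(methoxymethoxy)-2-[4-(methoxymethoxy)phenyl]-6,8-bis(3-methylbut-2-en-1-yl)-2,3-dihydro-4H-1-benzopyran-4-one | CC(C)=CCc1cc2c(c(CC=C(C)C)c1OCOC)O[C@H](c1ccc(OCOC)cc1)CC2=O | intermediate
12 | (2S)-7-hydroxy-2-(4-hydroxyphenyl)-6,8-bis(3-methylbut-2-en-1-yl)-2,3-dihydro-4H-1-benzopyran-4-one | CC(C)=CCc1cc2c(c(CC=C(C)C)c1O)O[C@H](c1ccc(O)cc1)CC2=O | target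

**Total step count:** 9
**Longest linear sequence:** 9 steps (1 to 12)

**Steps most likely to fail**

Step 8 (labelled proposed method). What may go wrong: decarbonylation of the acyl rhodium hydride, insertion in the exo sense leading to a benzofuranone, or poor facial selectivity in the hydride transfer. Fallback with known chemistry, setting out from 5 and coming back at 11: the stereocentre is made first and the same C3–C4 bond is closed by carbene catalysis. Commercial 2-bromo-1-(4-hydroxyphenyl)ethanone is protected (MOMCl, i-Pr2NEt, CH2Cl2, 0 °C) to 2-bromo-1-[4-(methoxymethoxy)phenyl]ethan-1-one F1. Corey–Bakshi–Shibata reduction ((S)-Me-CBS, BH3·SMe2, THF, −20 °C) should give (1S)-2-bromo-1-[4-(methoxymethoxy)phenyl]ethan-1-ol F2. Mitsunobu etherification of phenol 5 with F2 (PPh3, DIAD, toluene, 0 °C) proceeds with inversion at the benzylic carbon to give 2-{(1R)-2-bromo-1-[4-(methoxymethoxy)phenyl]ethoxy}-4-(methoxymethoxy)-3,5-bis(3-methylbut-2-en-1-yl)benzaldehyde F3. A thiazolium-derived N-heterocyclic carbene (thiazolium salt 10 mol%, Cs2CO3, dioxane, rt) then converts the formyl group into its Breslow intermediate, which displaces the bromide intramolecularly; this is the known carbene-catalysed nucleophilic substitution route to chroman-4-ones, and it gives 11. C2 is not touched in the ring closure; its descriptor changes from R to S only because the CH2Br group outranks the aryl group whereas the ring CH2 does not.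

Step 3. What may go wrong: allylboration of the formyl group by the boronate, protodebromination at the hindered C3 position, or coupling through the substituted allyl terminus to give reverse prenyl groups. Fallback, setting out from 3 and coming back at 8: phenol and formyl group are capped before the coupling, and a base-free organozinc coupling is used. Steglich esterification of 3 with 6 (DCC, DMAP, CH2Cl2) gives 2,4-dibromo-6-formyl-3-(methoxymethoxy)phenyl 4-(methoxymethoxy)benzoate F4. Acetalization (HC(OMe)3, PPTS) gives 2,4-dibromo-6-(dimethoxymethyl)-3-(methoxymethoxy)phenyl 4-(methoxymethoxy)benzoate F5. Linear-selective Negishi coupling with (3-methylbut-2-en-1-yl)zinc bromide F6 (made from prenyl bromide, Zn dust and LiCl in THF; Pd(OAc)2, CPhos, THF, rt) then installs both prenyl groups and gives 8.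

Step 7. What may go wrong: loss of the enol ether by acid hydrolysis while the acetal is being cleaved, returning phenol 5 and a ketone. Fallback, setting out from 5 and coming back at 10: the aryl–oxygen–vinyl bond is made directly on the free aldehyde, so no acetal and no methylenation are needed. 1-(4-Hydroxyphenyl)ethanone is protected (MOMCl, K2CO3, acetone) to 1-[4-(methoxymethoxy)phenyl]ethan-1-one F7. Enolization and triflation (KN(SiMe3)2, PhNTf2, THF, −78 °C) give 1-[4-(methoxymethoxy)phenyl]ethenyl trifluoromethanesulfonate F8. Palladium-catalysed C–O coupling of phenol 5 with F8 (Pd2(dba)3, 2-(di-tert-butylphosphino)biphenyl, K3PO4, toluene, 80 °C), the known coupling of phenols with enol triflates to aryl enol ethers, gives 10. This path is shorter but is kept in reserve because the doubly ortho-substituted phenol and base-induced elimination of the triflate to the aryl alkyne make it less certain than the ester methylenation.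

**Further compounds**
F1 | step 8 | 2-bromo-1-[4-(methoxymethoxy)phenyl]ethan-1-one | COCOc1ccc(cc1)C(=O)CBr
F2 | step 8 | (1S)-2-bromo-1-[4-(methoxymethoxy)phenyl]ethan-1-ol | O[C@H](CBr)c1ccc(OCOC)cc1
F3 | step 8 | 2-{(1R)-2-bromo-1-[4-(methoxymethoxy)phenyl]ethoxy}-4-(methoxymethoxy)-3,5-bis(3-methylbut-2-en-1-yl)benzaldehyde | O=Cc1cc(CC=C(C)C)c(OCOC)c(CC=C(C)C)c1O[C@@H](CBr)c1ccc(OCOC)cc1
F4 | step 3 | 2,4-dibromo-6-formyl-3-(methoxymethoxy)phenyl 4-(methoxymethoxy)benzoate | COCOc1ccc(cc1)C(=O)Oc1c(C=O)cc(Br)c(OCOC)c1Br
F5 | step 3 | 2,4-dibromo-6-(dimethoxymethyl)-3-(methoxymethoxy)phenyl 4-(methoxymethoxy)benzoate | COCOc1ccc(cc1)C(=O)Oc1c(C(OC)OC)cc(Br)c(OCOC)c1Br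
F6 | step 3 | (3-methylbut-2-en-1-yl)zinc bromide | CC(C)=CC[Zn]Br
F7 | step 7 | 1-[4-(methoxymethoxy)phenyl]ethan-1-one | COCOc1ccc(cc1)C(C)=O
F8 | step 7 | 1-[4-(methoxymethoxy)phenyl]ethenyl trifluoromethanesulfonate | COCOc1ccc(cc1)C(=C)OS(=O)(=O)C(F)(F)F
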